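**Remarks on the chemistry (assumptions and checks)**

- Structure check: the descriptors of 14 (6R,12S) and of 17 (3R,6'S) agree with their drawings and with each other, because no bond to either stereocentre is made or broken between them and the priority order O > CH2–C(sp2) > alkyl chain stays the same. No structure needed correction.
- The (S,S) series of (salen)Co(OAc) is taken to hydrolyse the (R)-enantiomer of a 2-alkyloxirane faster and to leave (S)-2. The sign of rotation of 2 is checked before use, and the (R,R) complex is used should the correlation be the reverse.
- 8 is taken as purchasable; where it is not, one N-acetylation (AcCl, Et3N) of commercial (R)-4-benzyl-1,3-thiazolidine-2-thione supplies it.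
- The titanium acetate aldol is assumed to run through the thione-chelated chair, so that the (4R)-auxiliary gives the 3R adduct. The configuration is confirmed on 10 by Mosher ester analysis, and the (4S)-auxiliary is used should the sense be the opposite.

## Structural features

The target is a 3,4-dihydroisocoumarin: a resorcinol ring A (C4a, C5, C6, C7, C8, C8a) shares the C4a–C8a bond with a six-membered δ-lactone ring B (C1, O2, C3, C4), and C3 carries a linear eleven-carbon chain (C1' to C11'). There are two stereocentres, C3 (R) in ring B and the carbinol C6' (S) in the chain. Five methylene groups separate them, so they do not stand next to each other, neither can steer the other, and each has to be set by a reagent. The fragile groups are the electron-rich resorcinol (oxidation, electrophiles), the lactone (opened by hydroxide or alkoxide, reclosed in acid) and the free secondary alcohol, which argues against late ether cleavage with boron or aluminium halides. The C8 hydroxyl is hydrogen-bonded to the C1 carbonyl and the C6 hydroxyl is para to C8a, so ring A behaves as a vinylogous acid and is ionised under base. The real difficulty is a 1,2,3,5-tetrasubstituted benzene of fixed pattern (acyl carbon on C8a, flanked by oxygen on C8 and by CH2 on C4a, with oxygen on C6) that must end as two free phenols next to a base-labile lactone, together with two remote stereocentres. The feature the key step exploits is that C1, C8, C6 and C4a are oxidised carbons in alternation, the imprint of a poly-β-carbonyl chain, and that the oxygen on C3 is δ to C1. An aldol bond C8a–C4a therefore closes ring A, and acyl transfer of C1 to the C3 oxygen closes ring B.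

## Logic of the disconnections

**17 to 14 (through 16 and 15).** The bonds cut are C1–O2 (ring B) and C4a–C8a (ring A). Cutting there removes both rings at once and leaves an open chain hung on one six-membered heterocycle that masks C1 and the C8 oxygen, so the phenols never need protecting groups. The gain is the whole bicycle and the substitution pattern of the arene. The demand is that only the aldol mode C8a to C4a operates and that the C3 oxygen stays silylated until ring A is aromatic. For that reason both carbinols in 14 carry triethylsilyl ethers, which are stable to amine base and removed by one fluoride reagent. 14 is also quenched with acetic acid and used without storage.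

**14 to 13 and 11.** The bond cut is C4a–C5, between a ketone carbon and the central methylene of the diketone. This is a Claisen-type cut at a carbonyl and divides the molecule into a three-ring-carbon-plus-three-chain-carbon nucleophile and an acyl donor that holds both stereocentres. The gain is convergence. The demand is acylation at the terminal carbon of a dianion without over-addition, without loss of the β-silyloxy group, and with a quench mild enough for silyl ethers.

**13 to 12.** The bond cut is C6–C7, between the ketone carbon and the methylene on the heterocycle. The gain is a commercial starting material. The demand is acylation at the γ-carbon of a dienolate and not at oxygen or at the α-carbon.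

**11 to 10 to 9, then to 7 and 8.** Two functional-group changes (O–Si at C3, N–C1 exchange of the acyl carrier) lead back to the aldol cut of C3–C4. C3 is then set under auxiliary control, independent of the remote C6', and the auxiliary makes the C3 epimers separable diastereomers. The demand is facial control for an acetate enolate that has no α-substituent.

**7 to 6 to 5.** The aldehyde carbon (future C3) is traced to a terminal alkene by cleavage of C=C. The alkene is inert in the preceding C–C bond formation, and one carbon is lost as planned. The demand is a silyl ether that survives ozone.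

**5 to 2 and 3 (through 4).** The bond cut is C4'–C5', next to the carbinol carbon. The C6' stereocentre is thereby bought as an epoxide and the rest of the chain as a primary organometallic. The demand is attack at the unsubstituted epoxide carbon only.

**2 to 1.** No bond of the skeleton is cut; the single enantiomer comes from the racemate by resolution. The demand is high selectivity of the catalyst and a clean separation of epoxide and diol.

## Other disconnections considered

**Alternative 1:** Ring A is cut through C4a–C5 and C8a–C8. The alkyne carbons of the ynoate methyl (5R,11S)-5,11-bis(triethylsilyloxy)hexadec-2-ynoate A2 become C4a and C8a, and C5 to C8 with both phenol oxygens come from 1-methoxy-1,3-bis(trimethylsilyloxy)buta-1,3-diene A3. The forward key step is a thermal [4+2] addition followed by loss of methanol to give methyl 2,4-dihydroxy-6-[(2R,8S)-2,8-bis(triethylsilyloxy)tridecyl]benzoate A1, which fluoride would desilylate and lactonise.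

- In its favour: A2 is a stable compound that can be purified and stored, and on this point the alternative is better than the chosen plan, whose 14 is sensitive. Both carbinols could come from epoxides (A2 from 6 by epoxidation, a second hydrolytic kinetic resolution, opening with a metalated propiolate ester and silylation), which is equal or better in stereochemical security than an acetate aldol.
- Against it here: an alkyl-substituted ynoate is only a moderate dienophile, so long heating with an excess of a moisture-sensitive diene is expected, with silyl transfer and diene decay in competition. The second resolution discards half of an advanced intermediate. The doubly ortho-substituted methyl ester of A1 is a poorer acyl donor than the dioxinone of 15.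
- Comparison: on structure the two plans are equal, since both deliver ring A with free phenols and no arene protecting group. On mechanism, the regiochemistry of the alternative rests on the polarisation of diene and dienophile, that of the chosen plan on a tether that allows one closure only. On step economy they are equal (about nine steps in one line against a longest line of nine).

**Alternative 2:** The cut removes the arene from ring B at C4a–C4 and C8a–C1. The lithium enolate of (4R)-4-[(6S)-6-(tert-butyldimethylsilyloxy)undecyl]oxetan-2-one A5 would add through its α-carbon to 3,5-dimethoxybenzyne A6, and the aryl anion would attack the lactone carbonyl. Fragmentation then leaves the aryne inserted into the Cα–C(O) bond, giving (3R)-3-[(6S)-6-(tert-butyldimethylsilyloxy)undecyl]-6,8-dimethoxyisochroman-1-one A4.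

- In its favour: two C–C bonds form and ring B is completed in one step from a simple arene precursor. The addition of a carbon nucleophile meta to the flanking methoxy group of A6 gives the required 6,8-pattern. C3 is carried in unchanged from A5. In convergence and in the number of steps to the bicycle (about five steps to A5 from 2, then one) this alternative is better than the chosen plan.
- Against it here: insertion of arynes into C–C bonds is established for doubly stabilised carbon acids, whereas the enolate of a simple β-lactone is fragile (ring opening, self-condensation) and the aryl anion may be protonated before it reaches the carbonyl. A4 still carries two methyl ethers. Their cleavage with BBr3 also removes the silyl ether and exposes the lactone and the secondary alcohol to a strong Lewis acid.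
- Comparison: on structure the alternative buys the arene and pays with phenol deprotection, whereas the chosen plan builds the arene and needs none. On mechanism the alternative has an unproven substrate class in its key step, the chosen plan merges two known steps. On step economy the alternative is about one step shorter at best, a gain that the demethylation may cancel.

**Alternative 3:** The cut is the C3–O2 bond. A flavin-dependent Baeyer–Villiger monooxygenase with O2 and NADPH recycling in mildly basic buffer would insert oxygen between the ketone carbon and C2 of 2-[(6S)-6-hydroxyundecyl]-5,7-dimethoxyindan-1-one A8, which epimerises at C2 under the conditions. The product would be (3R)-3-[(6S)-6-hydroxyundecyl]-6,8-dimethoxyisochroman-1-one A7. A8 would come from 5,7-dimethoxyindan-1-one A9 by attachment of an eleven-carbon electrophile derived from 2.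

- In its favour: C3 is set by a dynamic kinetic resolution on a substrate that needs no stereocontrol in its assembly, under very mild conditions. The reaction type is known for 2-alkylindan-1-ones. On the point of setting C3 without an auxiliary or a stoichiometric chiral reagent the alternative is better.
- Against it here: the enzyme would have to accept a long lipophilic chain and a methoxy group peri to the ketone. The electron-rich aryl group raises the tendency of aryl migration to the regioisomeric dihydrocoumarin. Epimerisation must outrun oxidation. The product again needs double O-demethylation next to a free alcohol and a lactone.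
- Comparison: on structure it shares the deprotection problem of alternative 2. On mechanism the selectivity lies in an enzyme pocket that cannot be predicted for this substrate, against substrate-enforced selectivity in the chosen plan. On step economy it is equal or slightly better (about eight to nine steps), provided the enzyme accepts A8.

Key step: step 10

## Route

Step 1
Reactants: 1 rac-2-pentyloxirane (1,2-epoxyheptane)
Product: 2 (S)-2-pentyloxirane
Conditions: (S,S)-(salen)Co(OAc) (0.5 mol %; acetate of the trivalent cobalt complex of (S,S)-N,N'-bis(3,5-di-tert-butylsalicylidene)-1,2-cyclohexanediamine), H2O (0.55 equiv), neat, 0 °C → rt; distillation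
Reagents that add atoms: none
Why: Hydrolytic kinetic resolution (Jacobsen): the chiral cobalt–salen complex activates epoxide and water cooperatively and should hydrolyse the (R)-epoxide far faster, so that the unreacted (S)-epoxide is left in high enantiomeric purity and is distilled from the diol. This sets C6'.

Step 2
Reactants: 2 (S)-2-pentyloxirane; 3 6-bromohex-1-ene
Product: 5 (S)-tridec-12-en-6-ol, via hex-5-enylmagnesium bromide 4 (not isolated)
Conditions: 3, Mg, THF, rt; then CuI (10 mol %), 2, THF, −30 → 0 °C; 1 M HCl
Reagents that add atoms: none
Why: Copper-catalysed SN2 opening of a monosubstituted epoxide by a primary Grignard reagent at the unsubstituted carbon; the C–O bond at the stereocentre is not touched, so the configuration is kept. Traces of cyclopentylmethyl isomer from the Grignard formation carry no alkene and are removed after step 4.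

Step 3
Reactants: 5 (S)-tridec-12-en-6-ol
Product: 6 triethyl[(6S)-tridec-12-en-6-yloxy]silane
Conditions: Et3SiCl, imidazole, CH2Cl2, 0 °C → rt
Reagents that add atoms: chlorotriethylsilane, CC[Si](Cl)(CC)CC
Why: Imidazole-promoted silylation of a secondary alcohol; the triethylsilyl ether should survive ozone, the titanium enolate at low temperature and lithium amides, and is cleaved by fluoride in step 10.

Step 4
Reactants: 6 triethyl[(6S)-tridec-12-en-6-yloxy]silane
Product: 7 (7S)-7-(triethylsilyloxy)dodecanal
Conditions: O3, CH2Cl2, −78 °C; then PPh3, −78 °C → rt
Reagents that add atoms: ozone, O=[O+][O-]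
Why: Ozonolysis of a terminal alkene with reductive work-up gives the aldehyde and removes the terminal carbon as formaldehyde; the silyl ether and the stereocentre are inert.

Step 5
Reactants: 7 (7S)-7-(triethylsilyloxy)dodecanal; 8 1-[(4R)-4-benzyl-2-thioxo-1,3-thiazolidin-3-yl]ethan-1-one
Product: 9 (3R,9S)-1-[(4R)-4-benzyl-2-thioxo-1,3-thiazolidin-3-yl]-3-hydroxy-9-(triethylsilyloxy)tetradecan-1-one
Conditions: 8, TiCl4, iPr2NEt, CH2Cl2, −78 → −40 °C; then 7, −78 °C; aq NH4Cl
Reagents that add atoms: none
Why: Auxiliary-controlled acetate aldol of a chlorotitanium enolate (Nagao-type N-acetylthiazolidinethione): in the thione-chelated chair the benzyl group shields one enolate face, and the aldehyde, with its chain equatorial, adds to the other face to give the 3R carbinol. The minor C3 epimer is a diastereomer and is removed by chromatography.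

Step 6
Reactants: 9 (3R,9S)-1-[(4R)-4-benzyl-2-thioxo-1,3-thiazolidin-3-yl]-3-hydroxy-9-(triethylsilyloxy)tetradecan-1-one
Product: 10 (3R,9S)-3-hydroxy-N-methoxy-N-methyl-9-(triethylsilyloxy)tetradecanamide
Conditions: MeONHMe·HCl, imidazole, CH2Cl2, rt
Reagents that add atoms: N,O-dimethylhydroxylamine hydrochloride, CNOC.Cl
Why: Aminolysis of the activated N-acylthiazolidinethione by the hydroxylamine under near-neutral conditions gives the Weinreb amide and returns the auxiliary; no retro-aldol or epimerisation is expected at room temperature.

Step 7
Reactants: 10 (3R,9S)-3-hydroxy-N-methoxy-N-methyl-9-(triethylsilyloxy)tetradecanamide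
Product: 11 (3R,9S)-N-methoxy-N-methyl-3,9-bis(triethylsilyloxy)tetradecanamide
Conditions: Et3SiCl, imidazole, DMF, 0 °C → rt
Reagents that add atoms: chlorotriethylsilane, CC[Si](Cl)(CC)CC
Why: Silylation of the β-hydroxyl removes the acidic proton and the retro-aldol path before the strongly basic step 9; the same silyl group on both oxygens lets one reagent free both in step 10.

Step 8
Reactants: 12 2,2,6-trimethyl-4H-1,3-dioxin-4-one
Product: 13 2,2-dimethyl-6-(2-oxopropyl)-4H-1,3-dioxin-4-one
Conditions: 12 (2 equiv), LiN(SiMe3)2 (2 equiv), THF, −78 °C; AcCl (1 equiv), −78 °C; 1 M HCl
Reagents that add atoms: acetyl chloride, CC(=O)Cl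
Why: Claisen-type C-acylation of the lithium dienolate of the dioxinone at its γ-carbon; the second equivalent of dienolate takes the acidic proton of the product, and the excess of 12 is recovered.

Step 9
Reactants: 13 2,2-dimethyl-6-(2-oxopropyl)-4H-1,3-dioxin-4-one; 11 (3R,9S)-N-methoxy-N-methyl-3,9-bis(triethylsilyloxy)tetradecanamide
Product: 14 6-[(6R,12S)-2,4-dioxo-6,12-bis(triethylsilyloxy)heptadecyl]-2,2-dimethyl-4H-1,3-dioxin-4-one
Conditions: 13 (2.5 equiv), LiN(iPr)2 (5 equiv), THF, −78 → −40 °C; then 11, −78 → −40 °C; AcOH, −78 °C; used directly
Reagents that add atoms: none
Why: C-acylation of the 1,3-dianion of the keto-dioxinone at its terminal, more basic carbon by a Weinreb amide, whose chelated tetrahedral intermediate prevents a second addition. The low temperature keeps E1cB loss of the β-silyloxy group slow, and the acetic acid quench spares the silyl ethers.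

Step 10
Reactants: 14 6-[(6R,12S)-2,4-dioxo-6,12-bis(triethylsilyloxy)heptadecyl]-2,2-dimethyl-4H-1,3-dioxin-4-one
Product: 17 (3R)-6,8-dihydroxy-3-[(6S)-6-hydroxyundecyl]isochroman-1-one, via bis(triethylsilyl) benzodioxinone 15 (not isolated), via desilylated benzodioxinone 16 (not isolated)
Conditions: Et3N (5 equiv), THF, rt; then Bu4NF (1 M in THF, 5 equiv), 0 → 40 °C; 1 M HCl to pH 3
Reagents that add atoms: none
Why: Et3N enolises the C5 and C7 methylene groups of the dioxoalkyl chain, and deprotonation at C7 turns the dioxinone into a dienolate whose α-carbon (future C8a) adds to the C4a ketone; E1cB loss of water and tautomerisation of the C6 ketone then give the aromatic benzodioxinone 15 with the C6 oxygen as a phenol. The closest known reaction type is the amine- or carbonate-mediated aromatisation of 6-(2,4-dioxoalkyl)dioxinones to isopropylidene-protected resorcylates, a laboratory copy of the aldol folding of a polyketide chain. Ring A closes by a 6-(enolendo)-exo-trig aldol addition, counted on the C8=C8a enol-ether double bond that lies inside the new ring, followed by dehydration. Bu4NF then cleaves both Si–O bonds (16), and the C3 alkoxide attacks the C1 carbonyl in a 6-exo-trig acyl substitution that closes ring B; the tetrahedral intermediate expels the acetal oxygen, which falls apart to acetone and the C8 phenoxide, as in the known alkoxide lactonisation of benzodioxinones. No stereocentre is formed, and C3 and C6' keep their configuration because only O–Si and acyl C–O bonds are made or broken. The step needs the C8a-to-C4a aldol to win over the Claisen mode (C5 onto C1) and over pyranone formation: C1 is tied into the dioxinone, so attack of C5 on it would pass through a strained bridged intermediate with a bridgehead double bond, and without heat no acylketene is formed. It also needs the C3 oxygen to stay masked until ring A is aromatic, since a free β-hydroxyl would add to the C6 ketone and dehydrate to a dihydropyranone; the silyl ether secures this, enolisation inside the 1,3-dicarbonyl units and not at C4 keeps loss of silanolate slow, and fluoride is added only when 14 is consumed. Excess fluoride and gentle warming are provided because the C6 phenoxide, para to C8a, lowers the electrophilicity of C1.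

## Compound list

1 | rac-2-pentyloxirane (1,2-epoxyheptane) | CCCCCC1CO1 | starting material
2 | (S)-2-pentyloxirane | CCCCC[C@H]1CO1 | intermediate
3 | 6-bromohex-1-ene | C=CCCCCBr | starting material
4 | hex-5-enylmagnesium bromide | C=CCCCC[Mg]Br | intermediate (not isolated)
5 | (S)-tridec-12-en-6-ol | CCCCC[C@H](O)CCCCCC=C | intermediate
6 | triethyl[(6S)-tridec-12-en-6-yloxy]silane | CCCCC[C@H](O[Si](CC)(CC)CC)CCCCCC=C | intermediate
7 | (7S)-7-(triethylsilyloxy)dodecanal | CCCCC[C@H](O[Si](CC)(CC)CC)CCCCCC=O | intermediate
8 | 1-[(4R)-4-benzyl-2-thioxo-1,3-thiazolidin-3-yl]ethan-1-one | CC(=O)N1C(=S)SC[C@H]1Cc1ccccc1 | starting material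
9 | (3R,9S)-1-[(4R)-4-benzyl-2-thioxo-1,3-thiazolidin-3-yl]-3-hydroxy-9-(triethylsilyloxy)tetradecan-1-one | CCCCC[C@H](O[Si](CC)(CC)CC)CCCCC[C@@H](O)CC(=O)N1C(=S)SC[C@H]1Cc1ccccc1 | intermediate
10 | (3R,9S)-3-hydroxy-N-methoxy-N-methyl-9-(triethylsilyloxy)tetradecanamide | CCCCC[C@H](O[Si](CC)(CC)CC)CCCCC[C@@H](O)CC(=O)N(C)OC | intermediate
11 | (3R,9S)-N-methoxy-N-methyl-3,9-bis(triethylsilyloxy)tetradecanamide | CCCCC[C@H](O[Si](CC)(CC)CC)CCCCC[C@@H](O[Si](CC)(CC)CC)CC(=O)N(C)OC | intermediate
12 | 2,2,6-trimethyl-4H-1,3-dioxin-4-one | CC1=CC(=O)OC(C)(C)O1 | starting material
13 | 2,2-dimethyl-6-(2-oxopropyl)-4H-1,3-dioxin-4-one | CC(=O)CC1=CC(=O)OC(C)(C)O1 | intermediate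
14 | 6-[(6R,12S)-2,4-dioxo-6,12-bis(triethylsilyloxy)heptadecyl]-2,2-dimethyl-4H-1,3-dioxin-4-one | CCCCC[C@H](O[Si](CC)(CC)CC)CCCCC[C@@H](O[Si](CC)(CC)CC)CC(=O)CC(=O)CC1=CC(=O)OC(C)(C)O1 | intermediate
15 | 7-hydroxy-2,2-dimethyl-5-[(2R,8S)-2,8-bis(triethylsilyloxy)tridecyl]-4H-1,3-benzodioxin-4-one | CCCCC[C@H](O[Si](CC)(CC)CC)CCCCC[C@@H](O[Si](CC)(CC)CC)Cc1cc(O)cc2OC(C)(C)OC(=O)c12 | intermediate (not isolated)
16 | 5-[(2R,8S)-2,8-dihydroxytridecyl]-7-hydroxy-2,2-dimethyl-4H-1,3-benzodioxin-4-one | CCCCC[C@H](O)CCCCC[C@@H](O)Cc1cc(O)cc2OC(C)(C)OC(=O)c12 | intermediate (not isolated)
17 | (3R)-6,8-dihydroxy-3-[(6S)-6-hydroxyundecyl]isochroman-1-one | CCCCC[C@H](O)CCCCC[C@@H]1Cc2cc(O)cc(O)c2C(=O)O1 | target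

## Step count and least certain steps

Total: 10 steps. Longest linear sequence: 9 steps (steps 1 to 7, 9 and 10, from 1 to 17); step 8 is a one-step side branch.

**Step 10 (key step).** The most likely failure is a slow or incomplete lactonisation. The C6 phenoxide donates into the C1 carbonyl, and the phenols buffer the alkoxide, so the acyl substitution may stall at 16. A second failure is early loss of the C3 silyl group before ring A is aromatic, which opens the paths to hemiketal formation and dehydration or to elimination of the C3 oxygen. The fallback sets out from 14 and comes back at 17. The sequence is stopped after the amine stage and 15 is isolated. Both silyl ethers are removed with HF·pyridine in THF to give 16. Aqueous LiOH in THF then opens the dioxinone to 2,4-dihydroxy-6-[(2R,8S)-2,8-dihydroxytridecyl]benzoic acid F1, and acidification at room temperature closes the δ-lactone by ordinary hydroxy-acid lactonisation. This path does not depend on the electrophilicity of the dioxinone carbonyl.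

**Step 5.** The most likely failure is poor facial selectivity, because an acetate enolate has no α-substituent to fix the chair, together with some desilylation by the Lewis acid. The fallback sets out from 7 and comes back at 10. A Roskamp homologation (ethyl diazoacetate, SnCl2 cat., CH2Cl2) gives ethyl (9S)-3-oxo-9-(triethylsilyloxy)tetradecanoate F2. Noyori hydrogenation (H2, RuCl2[(R)-BINAP], buffered EtOH), whose sense for β-keto esters of this type is well established, gives ethyl (3R,9S)-3-hydroxy-9-(triethylsilyloxy)tetradecanoate F3. Aminolysis with MeONHMe·HCl and iPrMgCl in THF at −20 °C gives 10.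

**Step 9.** The most likely failures are incomplete acylation through proton transfer from the α-methylene of the amide, E1cB loss of triethylsilanolate under the strongly basic dianion, and decay of the product on isolation by spontaneous aromatisation or desilylation on silica. The fallback sets out from 11 and comes back at 14. Reduction with iBu2AlH in THF at −78 °C gives (3R,9S)-3,9-bis(triethylsilyloxy)tetradecanal F4. Aldol addition of the same dianion of 13 at −78 °C, a faster and less basic-demanding reaction than the acylation, gives 6-[(4RS,6R,12S)-4-hydroxy-2-oxo-6,12-bis(triethylsilyloxy)heptadecyl]-2,2-dimethyl-4H-1,3-dioxin-4-one F5 as a mixture of C4 epimers. Oxidation with Dess–Martin periodinane (NaHCO3, CH2Cl2) removes the new stereocentre and gives 14.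

**Step 8.** The most likely failures are O-acylation and double acylation of the dienolate, which lower the throughput of this branch. The fallback sets out from 12 and comes back at 13. Vinylogous aldol addition of the lithium dienolate (LiN(iPr)2, THF, −78 °C) to acetaldehyde gives 6-(2-hydroxypropyl)-2,2-dimethyl-4H-1,3-dioxin-4-one F6, and oxidation with Dess–Martin periodinane gives 13.

## Further compounds

F1 | step 10 | 2,4-dihydroxy-6-[(2R,8S)-2,8-dihydroxytridecyl]benzoic acid | CCCCC[C@H](O)CCCCC[C@@H](O)Cc1cc(O)cc(O)c1C(=O)O
F2 | step 5 | ethyl (9S)-3-oxo-9-(triethylsilyloxy)tetradecanoate | CCCCC[C@H](O[Si](CC)(CC)CC)CCCCCC(=O)CC(=O)OCC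
F3 | step 5 | ethyl (3R,9S)-3-hydroxy-9-(triethylsilyloxy)tetradecanoate | CCCCC[C@H](O[Si](CC)(CC)CC)CCCCC[C@@H](O)CC(=O)OCC
F4 | step 9 | (3R,9S)-3,9-bis(triethylsilyloxy)tetradecanal | CCCCC[C@H](O[Si](CC)(CC)CC)CCCCC[C@@H](O[Si](CC)(CC)CC)CC=O
F5 | step 9 | 6-[(4RS,6R,12S)-4-hydroxy-2-oxo-6,12-bis(triethylsilyloxy)heptadecyl]-2,2-dimethyl-4H-1,3-dioxin-4-one | CCCCC[C@H](O[Si](CC)(CC)CC)CCCCC[C@@H](O[Si](CC)(CC)CC)CC(O)CC(=O)CC1=CC(=O)OC(C)(C)O1
F6 | step 8 | 6-(2-hydroxypropyl)-2,2-dimethyl-4H-1,3-dioxin-4-one | CC(O)CC1=CC(=O)OC(C)(C)O1
A1 | alternative 1 | methyl 2,4-dihydroxy-6-[(2R,8S)-2,8-bis(triethylsilyloxy)tridecyl]benzoate | CCCCC[C@H](O[Si](CC)(CC)CC)CCCCC[C@@H](O[Si](CC)(CC)CC)Cc1cc(O)cc(O)c1C(=O)OC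
A2 | alternative 1 | methyl (5R,11S)-5,11-bis(triethylsilyloxy)hexadec-2-ynoate | CCCCC[C@H](O[Si](CC)(CC)CC)CCCCC[C@@H](O[Si](CC)(CC)CC)CC#CC(=O)OC
A3 | alternative 1 | 1-methoxy-1,3-bis(trimethylsilyloxy)buta-1,3-diene | COC(O[Si](C)(C)C)=CC(=C)O[Si](C)(C)C
A4 | alternative 2 | (3R)-3-[(6S)-6-(tert-butyldimethylsilyloxy)undecyl]-6,8-dimethoxyisochroman-1-one | CCCCC[C@H](O[Si](C)(C)C(C)(C)C)CCCCC[C@@H]1Cc2cc(OC)cc(OC)c2C(=O)O1
A5 | alternative 2 | (4R)-4-[(6S)-6-(tert-butyldimethylsilyloxy)undecyl]oxetan-2-one | CCCCC[C@H](O[Si](C)(C)C(C)(C)C)CCCCC[C@@H]1CC(=O)O1
A6 | alternative 2 | 3,5-dimethoxybenzyne (1,2-didehydro-3,5-dimethoxybenzene) | COC1=CC(OC)=CC#C1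
A7 | alternative 3 | (3R)-3-[(6S)-6-hydroxyundecyl]-6,8-dimethoxyisochroman-1-one | CCCCC[C@H](O)CCCCC[C@@H]1Cc2cc(OC)cc(OC)c2C(=O)O1
A8 | alternative 3 | 2-[(6S)-6-hydroxyundecyl]-5,7-dimethoxyindan-1-one (both C2 epimers) | CCCCC[C@H](O)CCCCCC1Cc2cc(OC)cc(OC)c2C1=O
A9 | alternative 3 | 5,7-dimethoxyindan-1-one | COc1cc(OC)c2C(=O)CCc2c1
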